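At 30 h the reading shows how far each flask has got, but also what its charge allows.

all flasks: X 20 mM

| run | L | temperature | remark | time |
|---|---|---|---|---|
| ochre | 6.5 mM | 20 °C | run made earlier |  |
| teal | 15 mM | 40 °C | run made earlier |  |
| green | 27 mM | 20 °C | run made earlier |  |
| elm | 8.00 mM | 25 °C |  | 30 h |
| maple | 26.0 mM | 25 °C |  | 30 h |
| larch | 8.00 mM | 55 °C |  | 30 h |
| oak | 26.0 mM | 55 °C |  | 30 h |

| run | time / h | J / % | X / % |
|---|---|---|---|
| ochre | 4.00 | 7.2 | 89.1 |
| ochre | 8.00 | 12.1 | 78.4 |
| ochre | 12.0 | 15.8 | 68.8 |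
| ochre | 15.0 | 17.2 | 62.1 |
| ochre | 20.0 | 17.5 | 52.3 |
| teal | 0.667 | 12.1 | 81.0 |
| teal | 1.33 | 19.7 | 65.6 |
| teal | 3.00 | 29.6 | 36.9 |
| teal | 6.00 | 34.6 | 13.8 |
| teal | 10.0 | 36.4 | 4.8 |
| green | 1.50 | 3.0 | 94.0 |
| green | 3.00 | 5.6 | 89.0 |
| green | 6.00 | 10.6 | 79.0 |
| green | 12.0 | 15.8 | 61.0 |
| green | 20.0 | 19.9 | 42.1 |

(scatter of a reading: 0.3 percentage points)

1. the flasks by amount of J, in percent of the X charged, highest first, at 30 h (elm / maple / larch / oak)
2. the amount of J, in percent of the X charged of the flask you put first, at 30 h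
3. the amount of J, in percent of the X charged of the flask you put last, at 30 h

- a species is counted by the X in it: one E counts as two
- the numbers in the tables scatter by 0.3 percentage points (one standard deviation)
- on the list of suspects stand: L + G -> J; X + L <-> Z; X <-> G; X + J -> E

1. Suppose each J costs one L and each E holds one J and one X. In percent of the X charged, L spent is then J plus half of E, with E counted as two.

2. Way one, from the curve: J in ochre reads 17.2% at 15.0 h and 17.5% at 20.0 h, a step of 0.3 percentage points against a scatter of 0.3 points. J has stalled within the scatter.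

3. Way two, from the balance: reading all X missing at 20.0 h as E, ochre has spent 6.52 mM of L, close to its charge of 6.5 mM. The stall and the balance come from different things and agree, so ochre reads as a flask with L as limiting reagent.

4. Once X, G and Z are empty, J plus E is the whole charge. So J at the end is twice (L spent minus L*) over the X charged, where L* is the crossing charge, half the X charged: 10.0 mM.

5. Larch and elm hold 8.00 mM, less than L*. With the whole charge put in as L spent, the formula gives −20.0% for them, so my own reckoning sends J towards zero at the end, with 20.0% of the X left over as X and G. Teal at 40 °C, with 15 mM of L, had X down to 13.8% by 6.00 h, a time shorter than 30 h. Larch at 55 °C is hotter but holds less L, so that larch stands near this end by 30 h is my estimate. Oak and maple hold 26.0 mM, more than L*, and with the whole charge put in as L spent the formula gives 160%, beyond the whole X charged, so it sets them no number.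

The forecast: oak > maple > elm > larch, with 35% first and 8% last, on the ground “then remaining X eats J”. For larch my reckoning goes towards zero, where the forecast stands at 8%.

The flasks give oak > maple > elm > larch, with oak at 47.2% and larch at 0.0195%.

    L + G → J (k = 0.330 L mol⁻¹ s⁻¹, Ea = 36.0 kJ mol⁻¹)
    X + L ⇌ Z (K = 100 L mol⁻¹, k = 2.30 × 10⁻⁴ L mol⁻¹ s⁻¹, Ea = 75.0 kJ mol⁻¹, ΔH = −23.0 kJ mol⁻¹)
    X ⇌ G (K = 0.220, k = 1.20 × 10⁻⁵ s⁻¹, Ea = 89.0 kJ mol⁻¹, ΔH = −17.0 kJ mol⁻¹)
    X + J → E (k = 0.00160 L mol⁻¹ s⁻¹, Ea = 66.0 kJ mol⁻¹)
    (constants at 25 °C)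

Larch at 30.0 h holds X 17.9%, G 2.11% and E 80.0%; X and G together make the 20.0% reckoned. The neighbour is larch with 14 mM of L, which is 0.700 equiv and more than L*. At the end its X and Z stand at 0% and 0%, G at 0%, and 4.9% of its own L remains. The same formula on the L spent gives 33.1%. The flask holds E 66.9% and J 33.1%.

The readings were generated by integration for substances that don't exist.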